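The route rests on building outer ring A from a four-carbon and a two-carbon piece rather than differentiating three phenols on a finished ring. Ring A bears oxygen at C2, C4 and C6, yet only O4, wedged between the C3 methyl and the C5 butyryl, is methylated. Heating 3-methoxy-4-methylcyclobutenone with a triisopropylsiloxyalkyne whose propargylic CH2 (the future bridge) holds benzyl-protected ring B forms C1–C2, C5–C6 and C2–C3 in one pericyclic cascade and delivers O2 as free phenol, O4 as methyl ether and O6 as silyl ether. Deprotection, one Hoesch butyrylation per ring and capture of a ring C quinone methide at ring B's last free carbon complete the target.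

Key step: step 7

Remark on the chemistry: the target has no stereocentre and no stereogenic double bond, so every chiral intermediate is carried as a racemate. Ring A is numbered C1 (bridge), C2 (OH), C3 (CH3), C4 (OCH3), C5 (butyryl), C6 (OH). Ring B is the central ring. Ring C is the other outer ring, with its methoxy para to its butyryl.

Step 1
Reactants: 1 2-chloro-1,1-dimethoxyethane
Product: 3 methoxyethyne (methoxyacetylene), via sodium methoxyethynide 2 (not isolated)
Conditions: NaNH2 (3.1 equiv), liq. NH3, −33 °C; then cold aq. NaCl; distil into Et2O at −78 °C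
Reagents that add atoms: none
Why: Twofold β-elimination (loss of methanol, then of HCl) is the classical alkoxyacetylene synthesis from a chloroacetal, and the third equivalent of amide holds the product as its sodium salt 2 until the aqueous quench.

Step 2
Reactants: 3 methoxyethyne; 4 propanoyl chloride
Product: 6 3-methoxy-4-methylcyclobut-2-en-1-one (racemic), via methylketene 5 (not isolated)
Conditions: Et3N, Et2O, 0 °C → rt, slow addition of 4 to excess 3
Reagents that add atoms: none
Why: Dehydrochlorination gives methylketene, which is trapped in a thermal ketene–ynol ether [2+2] cycloaddition in which the nucleophilic terminal alkyne carbon bonds to the ketene carbonyl carbon, so methoxy ends at C3 and methyl at C4, and the single stereocentre forms as a racemate that is erased later.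

Step 3
Reactants: 7 2,4,6-trihydroxybenzaldehyde
Product: 8 2,4,6-tris(benzyloxy)benzaldehyde
Conditions: BnBr, K2CO3, DMF, 60 °C
Reagents that add atoms: benzyl bromide BrCc1ccccc1
Why: Williamson etherification should work because the formyl group lowers the carbon nucleophilicity of the ring enough for O-benzylation to outrun C-benzylation.

Step 4
Reactants: 8 2,4,6-tris(benzyloxy)benzaldehyde
Product: 9 1-[2,4,6-tris(benzyloxy)phenyl]prop-2-yn-1-ol (racemic)
Conditions: HC≡CMgBr, THF, 0 °C; then H2O (pH 7 buffer)
Reagents that add atoms: ethynylmagnesium bromide C#C[Mg]Br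
Why: Grignard 1,2-addition of an acetylide to a non-enolisable aldehyde brings in both alkyne carbons at once, and the racemic carbinol centre is removed in the next step.

Step 5
Reactants: 9 1-[2,4,6-tris(benzyloxy)phenyl]prop-2-yn-1-ol
Product: 10 1,3,5-tris(benzyloxy)-2-(prop-2-yn-1-yl)benzene
Conditions: Et3SiH (5 equiv), CF3CO2H (2 equiv), CH2Cl2, −40 → 0 °C, inverse addition of 9
Reagents that add atoms: none
Why: In this Kursanov–Parnes ionic hydrogenation the trialkoxyaryl group makes ionisation very easy and hydride is delivered to the benzylic carbon, while excess silane, low temperature and inverse addition suppress Friedel–Crafts self-alkylation and spare the benzyl ethers.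

Step 6
Reactants: 10 1,3,5-tris(benzyloxy)-2-(prop-2-yn-1-yl)benzene
Product: 13 triisopropyl({3-[2,4,6-tris(benzyloxy)phenyl]prop-1-yn-1-yl}oxy)silane, via lithium acetylide 11 (not isolated), via lithium ynolate 12 (not isolated)
Conditions: n-BuLi, THF, −78 °C; t-BuOOLi (from t-BuOOH and LiN(SiMe3)2), −78 → 0 °C; i-Pr3SiOTf, −78 → 0 °C
Reagents that add atoms: tert-butyl hydroperoxide CC(C)(C)OO; triisopropylsilyl trifluoromethanesulfonate CC(C)[Si](OS(=O)(=O)C(F)(F)F)(C(C)C)C(C)C
Why: Electrophilic oxygenation of a lithium acetylide by lithium tert-butyl peroxide (substitution at oxygen) gives the ynolate, and the bulky silyl triflate then reacts at oxygen rather than carbon, which is the standard passage from a terminal alkyne to a siloxyalkyne and needs only one equivalent of strong base next to the benzyl ethers.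

Step 7
Reactants: 6 3-methoxy-4-methylcyclobut-2-en-1-one; 13 triisopropyl({3-[2,4,6-tris(benzyloxy)phenyl]prop-1-yn-1-yl}oxy)silane
Product: 18 5-methoxy-6-methyl-2-{[2,4,6-tris(benzyloxy)phenyl]methyl}-3-[(triisopropylsilyl)oxy]phenol, via vinylketene 14 (not isolated), via alkenylcyclobutenone 15 (not isolated), via dienylketene 16 (not isolated), via cyclohexadienone 17 (not isolated)
Conditions: 6 (1.5 equiv), toluene, sealed tube, argon, 110 → 145 °C
Reagents that add atoms: none
Why: This is a Danheiser benzannulation in its siloxyalkyne form: conrotatory 4π opening of 6, with the methyl group turning outward, gives vinylketene 14, whose ketene C=C adds [2+2] to 13 to give 4-alkenylcyclobutenone 15. A second, reversible 4π opening gives dienylketene 16, and only the isomer that holds ketene and alkenyl group cis on the central double bond can react further. Ring A, the only ring formed, closes by disrotatory 6π electrocyclisation between the ketene carbon and the methyl-bearing terminus (C2–C3) to give dienone 17, which tautomerises irreversibly to phenol 18. No stereocentre is created for the target, since those of 6, 15 and 17 vanish on aromatisation. The one selectivity needed is the orientation of the [2+2] step, and the oxygen lone pair of 13 secures it by making the carbon that bears the arylmethyl group nucleophilic, so that it bonds to the ketene carbonyl carbon (C1–C2) while the siloxy carbon bonds to the former C2 of 6 (C5–C6). Benzyl ethers, silyl ether and enol ether tolerate neutral heating, and the low stationary concentration of 14 that reversible opening provides disfavours ketene self-condensation.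

Step 8
Reactants: 18 5-methoxy-6-methyl-2-{[2,4,6-tris(benzyloxy)phenyl]methyl}-3-[(triisopropylsilyl)oxy]phenol
Product: 19 5-methoxy-4-methyl-2-{[2,4,6-tris(benzyloxy)phenyl]methyl}benzene-1,3-diol
Conditions: Bu4NF, AcOH, THF, 0 °C
Reagents that add atoms: none
Why: Fluoride-induced Si–O cleavage of an aryl silyl ether is fast, the acetic acid buffer keeps the electron-rich phenoxide from air oxidation, and benzyl and methyl ethers are untouched.

Step 9
Reactants: 19 5-methoxy-4-methyl-2-{[2,4,6-tris(benzyloxy)phenyl]methyl}benzene-1,3-diol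
Product: 20 2-[(2,6-dihydroxy-4-methoxy-3-methylphenyl)methyl]benzene-1,3,5-triol
Conditions: H2 (1 atm), 10% Pd/C, EtOAc–MeOH, rt; used at once
Reagents that add atoms: none
Why: Catalytic hydrogenolysis removes the three aryl benzyl ethers under neutral conditions that leave the methyl ether and the diarylmethane C–C bonds intact.

Step 10
Reactants: 20 2-[(2,6-dihydroxy-4-methoxy-3-methylphenyl)methyl]benzene-1,3,5-triol
Product: 22 1-{3-[(3-butanoyl-2,4,6-trihydroxyphenyl)methyl]-2,4-dihydroxy-6-methoxy-5-methylphenyl}butan-1-one, via bis(ketiminium chloride) 21 (not isolated)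
Conditions: PrCN (excess), ZnCl2, HCl (g), Et2O, 0 °C; then H2O, 90 °C
Reagents that add atoms: butanenitrile CCCC#N; water O
Why: In this twofold Houben–Hoesch acylation ring A can react only at C5 and ring B at either of two equivalent carbons, each ring stops after one acylation because the ketiminium group deactivates it, and the mild ZnCl2/HCl medium spares the methoxy group that ends up ortho to the new ketone.

Step 11
Reactants: 23 2-methylbenzene-1,3,5-triol
Product: 24 1-(2,4,6-trihydroxy-3-methylphenyl)butan-1-one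
Conditions: PrCOCl, AlCl3, CH2Cl2–PhNO2, 0 → 40 °C
Reagents that add atoms: butanoyl chloride CCCC(Cl)=O
Why: Friedel–Crafts acylation of a phloroglucinol whose two free carbons are equivalent gives a single ketone, and the acyl group shuts down a second acylation.

Step 12
Reactants: 24 1-(2,4,6-trihydroxy-3-methylphenyl)butan-1-one
Product: 25 1-(2,6-dihydroxy-4-methoxy-3-methylphenyl)butan-1-one
Conditions: Me2SO4 (1 equiv), K2CO3 (1 equiv), acetone, rt
Reagents that add atoms: dimethyl sulfate COS(=O)(=O)OC
Why: Selective Williamson O-methylation should occur at the hydroxyl para to the ketone, which is the most acidic and the only one not engaged with the carbonyl, and that is exactly the pattern ring C requires.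

Step 13
Reactants: 25 1-(2,6-dihydroxy-4-methoxy-3-methylphenyl)butan-1-one
Product: 26 1-{3-[(dimethylamino)methyl]-2,6-dihydroxy-4-methoxy-5-methylphenyl}butan-1-one
Conditions: aq. CH2O and aq. Me2NH (premixed, 1.5 equiv each), EtOH, 0 °C → rt
Reagents that add atoms: formaldehyde C=O; dimethylamine CNC
Why: Mannich aminomethylation takes place at the only unsubstituted ring carbon, ortho to a phenol, and the premixed excess of iminium source consumes 25 quickly so that it cannot intercept the product.

Step 14
Reactants: 22 1-{3-[(3-butanoyl-2,4,6-trihydroxyphenyl)methyl]-2,4-dihydroxy-6-methoxy-5-methylphenyl}butan-1-one; 26 1-{3-[(dimethylamino)methyl]-2,6-dihydroxy-4-methoxy-5-methylphenyl}butan-1-one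
Product: 28 1-{3-[(3-butanoyl-2,6-dihydroxy-4-methoxy-5-methylphenyl)methyl]-5-[(3-butanoyl-2,4-dihydroxy-6-methoxy-5-methylphenyl)methyl]-2,4,6-trihydroxyphenyl}butan-1-one (target), via ring C ortho-quinone methide 27 (not isolated)
Conditions: 26 (1.1 equiv), 1,4-dioxane, 85 °C, N2 sweep
Reagents that add atoms: none
Why: Thermal loss of dimethylamine from the ortho-hydroxybenzylamine gives quinone methide 27, which has no free ring carbon of its own and is taken up in a conjugate, Friedel–Crafts-type addition by the single unsubstituted aromatic carbon of 22, the established way to unsymmetrical methylene-bridged acylphloroglucinols.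

Compound list
1 | 2-chloro-1,1-dimethoxyethane | COC(CCl)OC | starting material
2 | sodium methoxyethynide | [Na+].[C-]#COC | intermediate
3 | methoxyethyne | C#COC | intermediate
4 | propanoyl chloride | CCC(Cl)=O | starting material
5 | methylketene (prop-1-en-1-one) | CC=C=O | intermediate
6 | 3-methoxy-4-methylcyclobut-2-en-1-one (racemic) | COC1=CC(=O)C1C | intermediate
7 | 2,4,6-trihydroxybenzaldehyde | O=Cc1c(O)cc(O)cc1O | starting material
8 | 2,4,6-tris(benzyloxy)benzaldehyde | O=Cc1c(OCc2ccccc2)cc(OCc2ccccc2)cc1OCc1ccccc1 | intermediate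
9 | 1-[2,4,6-tris(benzyloxy)phenyl]prop-2-yn-1-ol (racemic) | C#CC(O)c1c(OCc2ccccc2)cc(OCc2ccccc2)cc1OCc1ccccc1 | intermediate
10 | 1,3,5-tris(benzyloxy)-2-(prop-2-yn-1-yl)benzene | C#CCc1c(OCc2ccccc2)cc(OCc2ccccc2)cc1OCc1ccccc1 | intermediate
11 | lithium 3-[2,4,6-tris(benzyloxy)phenyl]prop-1-yn-1-ide | [Li+].[C-]#CCc1c(OCc2ccccc2)cc(OCc2ccccc2)cc1OCc1ccccc1 | intermediate
12 | lithium 3-[2,4,6-tris(benzyloxy)phenyl]prop-1-yn-1-olate | [Li+].[O-]C#CCc1c(OCc2ccccc2)cc(OCc2ccccc2)cc1OCc1ccccc1 | intermediate
13 | triisopropyl({3-[2,4,6-tris(benzyloxy)phenyl]prop-1-yn-1-yl}oxy)silane | CC(C)[Si](OC#CCc1c(OCc2ccccc2)cc(OCc2ccccc2)cc1OCc1ccccc1)(C(C)C)C(C)C | intermediate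
14 | (3Z)-3-methoxypenta-1,3-dien-1-one (vinylketene) | O=C=C/C(OC)=C/C | intermediate
15 | 4-[(1Z)-1-methoxyprop-1-en-1-yl]-2-{[2,4,6-tris(benzyloxy)phenyl]methyl}-3-[(triisopropylsilyl)oxy]cyclobut-2-en-1-one (racemic) | O=C1C(Cc2c(OCc3ccccc3)cc(OCc3ccccc3)cc2OCc2ccccc2)=C(O[Si](C(C)C)(C(C)C)C(C)C)C1/C(OC)=C/C | intermediate
16 | (3E,5Z)-5-methoxy-2-{[2,4,6-tris(benzyloxy)phenyl]methyl}-3-[(triisopropylsilyl)oxy]hepta-1,3,5-trien-1-one (dienylketene) | O=C=C(Cc1c(OCc2ccccc2)cc(OCc2ccccc2)cc1OCc1ccccc1)/C(O[Si](C(C)C)(C(C)C)C(C)C)=C\C(OC)=C\C | intermediate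
17 | 5-methoxy-6-methyl-2-{[2,4,6-tris(benzyloxy)phenyl]methyl}-3-[(triisopropylsilyl)oxy]cyclohexa-2,4-dien-1-one (racemic) | CC1C(OC)=CC(O[Si](C(C)C)(C(C)C)C(C)C)=C(Cc2c(OCc3ccccc3)cc(OCc3ccccc3)cc2OCc2ccccc2)C1=O | intermediate
18 | 5-methoxy-6-methyl-2-{[2,4,6-tris(benzyloxy)phenyl]methyl}-3-[(triisopropylsilyl)oxy]phenol | Cc1c(O)c(Cc2c(OCc3ccccc3)cc(OCc3ccccc3)cc2OCc2ccccc2)c(O[Si](C(C)C)(C(C)C)C(C)C)cc1OC | intermediate
19 | 5-methoxy-4-methyl-2-{[2,4,6-tris(benzyloxy)phenyl]methyl}benzene-1,3-diol | Cc1c(O)c(Cc2c(OCc3ccccc3)cc(OCc3ccccc3)cc2OCc2ccccc2)c(O)cc1OC | intermediate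
20 | 2-[(2,6-dihydroxy-4-methoxy-3-methylphenyl)methyl]benzene-1,3,5-triol | Cc1c(O)c(Cc2c(O)cc(O)cc2O)c(O)cc1OC | intermediate
21 | bis(ketiminium chloride) of 22 | CCCC(=[NH2+])c1c(O)cc(O)c(Cc2c(O)c(C)c(OC)c(C(=[NH2+])CCC)c2O)c1O.[Cl-].[Cl-] | intermediate
22 | 1-{3-[(3-butanoyl-2,4,6-trihydroxyphenyl)methyl]-2,4-dihydroxy-6-methoxy-5-methylphenyl}butan-1-one | CCCC(=O)c1c(O)cc(O)c(Cc2c(O)c(C)c(OC)c(C(=O)CCC)c2O)c1O | intermediate
23 | 2-methylbenzene-1,3,5-triol | Cc1c(O)cc(O)cc1O | starting material
24 | 1-(2,4,6-trihydroxy-3-methylphenyl)butan-1-one | CCCC(=O)c1c(O)cc(O)c(C)c1O | intermediate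
25 | 1-(2,6-dihydroxy-4-methoxy-3-methylphenyl)butan-1-one | CCCC(=O)c1c(O)cc(OC)c(C)c1O | intermediate
26 | 1-{3-[(dimethylamino)methyl]-2,6-dihydroxy-4-methoxy-5-methylphenyl}butan-1-one | CCCC(=O)c1c(O)c(CN(C)C)c(OC)c(C)c1O | intermediate
27 | 2-butanoyl-3-hydroxy-5-methoxy-4-methyl-6-methylidenecyclohexa-2,4-dien-1-one (ring C ortho-quinone methide) | C=C1C(=O)C(C(=O)CCC)=C(O)C(C)=C1OC | intermediate
28 | 1-{3-[(3-butanoyl-2,6-dihydroxy-4-methoxy-5-methylphenyl)methyl]-5-[(3-butanoyl-2,4-dihydroxy-6-methoxy-5-methylphenyl)methyl]-2,4,6-trihydroxyphenyl}butan-1-one | CCCC(=O)c1c(O)c(Cc2c(O)c(C)c(OC)c(C(=O)CCC)c2O)c(O)c(Cc2c(O)c(C(=O)CCC)c(O)c(C)c2OC)c1O | target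

Total step count: 14
Longest linear sequence: 9 steps (3, 4, 5, 6, 7, 8, 9, 10, 14)

Steps most likely to fail

**Step 7.** The vinylogous-ester stabilisation of the cyclobutenone may push its ring opening to temperatures at which the siloxyalkyne slowly isomerises or the ketene is lost to self-condensation. The cascade would then stall before the [2+2] step.
- The fallback sets out from 24 and comes back at 22. It takes ring A from the aromatic pool instead of building it.
- Twofold benzylation of 24 (BnBr, K2CO3, acetone) should spare the hydroxyl locked between methyl and carbonyl and give 1-[4,6-bis(benzyloxy)-2-hydroxy-3-methylphenyl]butan-1-one F1.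
- Forcing methylation (Me2SO4, K2CO3, acetone, reflux) should give 1-[4,6-bis(benzyloxy)-2-methoxy-3-methylphenyl]butan-1-one F2.
- Hydrogenolysis (H2, Pd/C, EtOAc) should give 1-(4,6-dihydroxy-2-methoxy-3-methylphenyl)butan-1-one F3.
- Mannich reaction at its only free carbon (CH2O, Me2NH, EtOH) should give 1-{3-[(dimethylamino)methyl]-2,4-dihydroxy-6-methoxy-5-methylphenyl}butan-1-one F4.
- Heating F4 in dioxane with an excess of commercial 1-(2,4,6-trihydroxyphenyl)butan-1-one should give 22 by the same elimination–addition as in step 14.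

**Step 10.** Three things may go wrong before both rings are deactivated. Acid may promote exchange of the methylene bridge by ipso-protonation and retro-Friedel–Crafts cleavage. Two ortho hydroxyls may cyclodehydrate across the bridge. Acylation may also stay incomplete at the more crowded ring A position.
- The fallback sets out from 19 and comes back at 22. It installs both ketones on the fully protected diarylmethane without strong protic acid.
- Benzylation of 19 (BnBr, K2CO3, DMF) should give 1,3-bis(benzyloxy)-5-methoxy-4-methyl-2-{[2,4,6-tris(benzyloxy)phenyl]methyl}benzene F5.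
- Twofold Vilsmeier–Haack formylation (POCl3, DMF) stops at one formyl group per ring and should give 2,4-bis(benzyloxy)-3-{[2,4,6-tris(benzyloxy)-3-formylphenyl]methyl}-6-methoxy-5-methylbenzaldehyde F6.
- Addition of n-PrMgCl should give, as a mixture of diastereomers, 1-{2,4-bis(benzyloxy)-3-[(2,4,6-tris(benzyloxy)-3-(1-hydroxybutyl)phenyl)methyl]-6-methoxy-5-methylphenyl}butan-1-ol F7.
- Oxidation with Dess–Martin periodinane should give 1-{2,4-bis(benzyloxy)-3-[(2,4,6-tris(benzyloxy)-3-butanoylphenyl)methyl]-6-methoxy-5-methylphenyl}butan-1-one F8.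
- Hydrogenolysis of F8 (H2, Pd/C, EtOAc) should give 22.

**Step 14.** Capture of the quinone methide at the crowded, doubly hydrogen-bonded ring B carbon may be slow, which leaves time for self-condensation of the methide. The liberated amine may also promote exchange of the bridge that is already in place.
- The fallback sets out from 22 and comes back at 28. It inverts the roles of the partners.
- Mannich reaction of 22 at its last free carbon (CH2O, Me2NH, EtOH, 0 °C) should give 1-{3-[(3-butanoyl-5-[(dimethylamino)methyl]-2,4,6-trihydroxyphenyl)methyl]-2,4-dihydroxy-6-methoxy-5-methylphenyl}butan-1-one F9.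
- Warming F9 with an excess of the cheap, more nucleophilic ketone 25 makes ring B the electrophile. The single free carbon of 25 then closes the second bridge to give 28.

Further compounds
F1 | step 7 | 1-[4,6-bis(benzyloxy)-2-hydroxy-3-methylphenyl]butan-1-one | CCCC(=O)c1c(O)c(C)c(OCc2ccccc2)cc1OCc1ccccc1
F2 | step 7 | 1-[4,6-bis(benzyloxy)-2-methoxy-3-methylphenyl]butan-1-one | CCCC(=O)c1c(OC)c(C)c(OCc2ccccc2)cc1OCc1ccccc1
F3 | step 7 | 1-(4,6-dihydroxy-2-methoxy-3-methylphenyl)butan-1-one | CCCC(=O)c1c(OC)c(C)c(O)cc1O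
F4 | step 7 | 1-{3-[(dimethylamino)methyl]-2,4-dihydroxy-6-methoxy-5-methylphenyl}butan-1-one | CCCC(=O)c1c(OC)c(C)c(O)c(CN(C)C)c1O
F5 | step 10 | 1,3-bis(benzyloxy)-5-methoxy-4-methyl-2-{[2,4,6-tris(benzyloxy)phenyl]methyl}benzene | Cc1c(OCc2ccccc2)c(Cc2c(OCc3ccccc3)cc(OCc3ccccc3)cc2OCc2ccccc2)c(OCc2ccccc2)cc1OC
F6 | step 10 | 2,4-bis(benzyloxy)-3-{[2,4,6-tris(benzyloxy)-3-formylphenyl]methyl}-6-methoxy-5-methylbenzaldehyde | Cc1c(OCc2ccccc2)c(Cc2c(OCc3ccccc3)cc(OCc3ccccc3)c(C=O)c2OCc2ccccc2)c(OCc2ccccc2)c(C=O)c1OC
F7 | step 10 | 1-{2,4-bis(benzyloxy)-3-[(2,4,6-tris(benzyloxy)-3-(1-hydroxybutyl)phenyl)methyl]-6-methoxy-5-methylphenyl}butan-1-ol (mixture of diastereomers) | Cc1c(OCc2ccccc2)c(Cc2c(OCc3ccccc3)cc(OCc3ccccc3)c(C(O)CCC)c2OCc2ccccc2)c(OCc2ccccc2)c(C(O)CCC)c1OC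
F8 | step 10 | 1-{2,4-bis(benzyloxy)-3-[(2,4,6-tris(benzyloxy)-3-butanoylphenyl)methyl]-6-methoxy-5-methylphenyl}butan-1-one | Cc1c(OCc2ccccc2)c(Cc2c(OCc3ccccc3)cc(OCc3ccccc3)c(C(=O)CCC)c2OCc2ccccc2)c(OCc2ccccc2)c(C(=O)CCC)c1OC
F9 | step 14 | 1-{3-[(3-butanoyl-5-[(dimethylamino)methyl]-2,4,6-trihydroxyphenyl)methyl]-2,4-dihydroxy-6-methoxy-5-methylphenyl}butan-1-one | CCCC(=O)c1c(O)c(CN(C)C)c(O)c(Cc2c(O)c(C)c(OC)c(C(=O)CCC)c2O)c1O
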